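**Retrosynthetic overview**
1. Endgame: hydrogenolysis of four benzyl groups releases the target from its protected hemiketal. That hemiketal comes from a (2R,3S)-2,3-epoxychroman-4-one by reductive cleavage of the C3–O bond. The labile C2 stereocentre is therefore stored as an oxirane C–O bond, set by catalyst-controlled epoxidation of the C2=C3 bond of a 2-(arylmethyl)-5-heptylchromone.
2. The heptyl chain is placed on C5 by Negishi coupling of a 5-bromochromone. The bromine first serves as regiochemical director of the key step.
3. Key disconnection: ring B is cut at O1–C8a and C4–C4a (and at O1–C2) to 5-(benzyloxy)-3-bromobenzyne and a 4-arylbuta-2,3-dienoic acid. The aryne inserts into the acyl C–O bond of the acid, and the freed phenolate closes on C2.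
4. Enabling feature: in ring A the ring oxygen O1 (on C8a) and the acyl carbon C4 (on C4a) sit on adjacent carbons, a 2-acylphenol pattern that is the footprint of an aryne inserted into C(=O)–O. C2 lies β to C4 at the ketone oxidation level, and C5, next to C4a, can hold an inductive director.
5. Ring order: rings A and C are bought (4-(benzyloxy)phenol, orsellinic acid). Ring B is formed in the key step. A temporary oxirane on C2–C3 is closed and reopened afterwards.

Key step: step 7

Assumption: C2 is a hemiketal carbon whose only racemisation path is acid- or base-catalysed ring–chain tautomerism, so it is taken as configurationally stable in neutral, cold media, and the last two steps and the isolation are kept neutral and at or below room temperature.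

Step 1
Reactants: 1 4-(benzyloxy)phenol
Product: 2 4-(benzyloxy)-2,6-dibromophenol
Conditions: NBS (2.1 equiv), i-Pr2NH (cat.), CH2Cl2, 0 °C to rt
Reagents that add atoms: N-bromosuccinimide, O=C1CCC(=O)N1Br
Why: Electrophilic aromatic bromination: the free hydroxyl group outranks the benzyl ether as director and its para position is blocked, so both bromines enter ortho to OH and give a symmetric product in which the later mono-exchange is unambiguous.

Step 2
Reactants: 2 4-(benzyloxy)-2,6-dibromophenol
Product: 5 4-(benzyloxy)-2-bromo-6-(trimethylsilyl)phenyl trifluoromethanesulfonate, via aryl silyl ether 3 (not isolated), via lithium silylphenolate 4 (not isolated)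
Conditions: HMDS, THF, 70 °C, then evaporation; n-BuLi (1.05 equiv), THF, −78 °C; Tf2O, −78 °C to 0 °C
Reagents that add atoms: hexamethyldisilazane, C[Si](C)(C)N[Si](C)(C)C; n-butyllithium, [Li]CCCC (lithium of 4); trifluoromethanesulfonic anhydride, O=S(=O)(OS(=O)(=O)C(F)(F)F)C(F)(F)F
Why: O-silylation, bromine–lithium exchange, retro-Brook (1,3 O-to-C) silyl migration and O-triflation form the standard entry to 2-silylaryl triflates, and because the two bromines are equivalent one equivalent of n-BuLi can give only one product while the second bromine stays as director.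

Step 3
Reactants: 6 orsellinic acid (2,4-dihydroxy-6-methylbenzoic acid)
Product: 7 benzyl 2,4-bis(benzyloxy)-6-methylbenzoate
Conditions: BnBr (3.5 equiv), K2CO3, DMF, rt to 50 °C
Reagents that add atoms: benzyl bromide, BrCc1ccccc1
Why: Williamson-type O-alkylation of the carboxylate and of both phenolates installs three groups that all fall in the final neutral hydrogenolysis.

Step 4
Reactants: 7 benzyl 2,4-bis(benzyloxy)-6-methylbenzoate
Product: 9 {3,5-bis(benzyloxy)-2-[(benzyloxy)carbonyl]phenyl}acetic acid, via benzylic lithium compound 8 (not isolated)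
Conditions: LDA (1.2 equiv), THF, −78 °C; CO2 (dry gas), −78 °C to 0 °C; 1 M HCl
Reagents that add atoms: lithium diisopropylamide, [Li]N(C(C)C)C(C)C (lithium of 8); carbon dioxide, O=C=O
Why: Lateral (benzylic) lithiation of an ortho-toluate followed by carboxylation: the ortho ester acidifies the methyl group, its two ortho substituents shield it from attack by the anion, and carbon dioxide traps the benzylic carbanion as the arylacetic acid.

Step 5
Reactants: 9 {3,5-bis(benzyloxy)-2-[(benzyloxy)carbonyl]phenyl}acetic acid; 10 tert-butyl (triphenylphosphoranylidene)acetate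
Product: 13 tert-butyl 4-{3,5-bis(benzyloxy)-2-[(benzyloxy)carbonyl]phenyl}buta-2,3-dienoate (racemic allene), via acid chloride 11 (not isolated), via arylketene 12 (not isolated)
Conditions: (COCl)2, DMF (cat.), CH2Cl2, 0 °C to rt, evaporation; 10, Et3N (1.1 equiv), CH2Cl2, 0 °C to rt
Reagents that add atoms: oxalyl chloride, O=C(Cl)C(=O)Cl (chlorine of 11)
Why: Wittig olefination of a ketene: triethylamine dehydrochlorinates the arylacetyl chloride to the arylketene, whose C=O bond is olefinated by the stabilised ylide to give the 2,3-allenoate directly (a standard allenoate synthesis), which places C2 at the ketone oxidation level without a β-keto acid that could decarboxylate or attack the ring C ester.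

Step 6
Reactants: 13 tert-butyl 4-{3,5-bis(benzyloxy)-2-[(benzyloxy)carbonyl]phenyl}buta-2,3-dienoate
Product: 14 4-{3,5-bis(benzyloxy)-2-[(benzyloxy)carbonyl]phenyl}buta-2,3-dienoic acid (racemic allene)
Conditions: TFA/CH2Cl2 (1:4), 0 °C, then evaporation with toluene; used at once
Reagents that add atoms: none
Why: Acidolysis of a tert-butyl ester (loss of the tert-butyl cation as isobutene) frees the acid without hydroxide, which would add to the central allene carbon, and the hindered benzyl ester and the benzyl ethers of the ester-deactivated ring should tolerate short, cold exposure to the acid.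

Step 7
Reactants: 5 4-(benzyloxy)-2-bromo-6-(trimethylsilyl)phenyl trifluoromethanesulfonate; 14 4-{3,5-bis(benzyloxy)-2-[(benzyloxy)carbonyl]phenyl}buta-2,3-dienoic acid
Product: 17 benzyl 2,4-bis(benzyloxy)-6-{[7-(benzyloxy)-5-bromo-4-oxo-4H-chromen-2-yl]methyl}benzoate, via aryne 15 (not isolated), via hydroxyaryl allenyl ketone 16 (not isolated)
Conditions: 5 (1.5 equiv, in portions), CsF (4 equiv), THF (0.05 M), sealed tube, 110–125 °C
Reagents that add atoms: none
Why: Fluoride removes the silyl group of 5 and triflate leaves to give aryne 15; the carboxylate of 14 adds through oxygen to the aryne carbon remote from bromine (future C8a), the aryl anion thus placed next to bromine (future C4a) attacks the carbonyl carbon of the aryl ester just formed, and the four-membered alkoxide opens to the phenolate of 16, so the aryne has been inserted into the acyl C–O bond and both the O1–C8a and the C4–C4a bonds are made. The closest known reaction type is the fluoride-induced C–O insertion of arynes into carboxylic acids, which with alkenoic and alkynoic acids runs on to chroman-4-ones and chromones. The transient four-membered ring closes 4-exo-trig and ring B closes 6-endo-dig when the phenolate oxygen adds to the central sp carbon (C2) of the allenyl ketone, after which γ-protonation of the dienolate by the bifluoride formed from the acid proton gives the 2-(arylmethyl)chromone, so the equation needs no further reagent. No stereocentre is created, since the racemic allene axis of 14 is erased and 17 is achiral. The step needs regioselectivity in the first addition, which is secured by the C–Br bond next to one aryne carbon: its inductive pull distorts the aryne, stabilises the developing anion beside it and shields that carbon, whereas a heptyl group at this place would give little bias and is therefore introduced afterwards. It also needs acyl capture to outrun protonation and bromide loss from the ortho-bromoaryl anion, for which the carbonyl group held in the same molecule, the high temperature and the dilute aprotic medium are chosen, and attack through oxygen is assured because a carboxylate has no nucleophilic carbon.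

Step 8
Reactants: 17 benzyl 2,4-bis(benzyloxy)-6-{[7-(benzyloxy)-5-bromo-4-oxo-4H-chromen-2-yl]methyl}benzoate; 18 heptylzinc bromide (0.5 M in THF)
Product: 19 benzyl 2,4-bis(benzyloxy)-6-{[7-(benzyloxy)-5-heptyl-4-oxo-4H-chromen-2-yl]methyl}benzoate
Conditions: 18 (1.5 equiv), Pd(OAc)2 (2 mol %), SPhos (4 mol %), THF, rt to 50 °C
Reagents that add atoms: none
Why: Negishi coupling: oxidative addition of zerovalent palladium into the C5–Br bond next to the carbonyl-bearing carbon, transmetalation from the primary alkylzinc reagent and reductive elimination, which the bulky biaryl phosphine makes faster than β-hydride elimination, replace the director by the heptyl chain, and the weakly basic zinc reagent leaves the esters, the pyrone ring and the acidic C2–CH2 group alone.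

Step 9
Reactants: 19 benzyl 2,4-bis(benzyloxy)-6-{[7-(benzyloxy)-5-heptyl-4-oxo-4H-chromen-2-yl]methyl}benzoate
Product: 20 benzyl 2,4-bis(benzyloxy)-6-{[(2R,3S)-7-(benzyloxy)-2,3-epoxy-5-heptyl-4-oxochroman-2-yl]methyl}benzoate (chromanone numbering; oxirane cis-fused to ring B)
Conditions: [N,N'-bis(3,5-di-tert-butylsalicylidene)-trans-cyclohexane-1,2-diaminato]MnCl (10 mol %, enantiomer giving 20), dimethyldioxirane (acetone solution, 2 equiv, slow addition), CH2Cl2, 4 Å MS, −20 °C to 0 °C
Reagents that add atoms: dimethyldioxirane, CC1(C)OO1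
Why: Jacobsen–Katsuki epoxidation: the oxomanganese species formed from the chiral salen complex and the neutral, anhydrous oxidant delivers oxygen to one face of the C2=C3 enol-ether bond of ring B (enantioselective for this chromone double bond in 3-aryl congeners, and with a flat conjugated terminus at C3 and a bulky terminus at C2 arranged as in 2,2-dialkylchromenes), so the appropriate catalyst enantiomer should fix C2 as R, and C3 follows as S because the oxirane can only be cis-fused.

Step 10
Reactants: 20 benzyl 2,4-bis(benzyloxy)-6-{[(2R,3S)-7-(benzyloxy)-2,3-epoxy-5-heptyl-4-oxochroman-2-yl]methyl}benzoate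
Product: 21 benzyl 2,4-bis(benzyloxy)-6-{[(2R)-7-(benzyloxy)-5-heptyl-2-hydroxy-4-oxochroman-2-yl]methyl}benzoate
Conditions: SmI2 (2.2 equiv, 0.1 M in THF), MeOH, THF, −90 °C, 10 min; pH 7 phosphate buffer, −78 °C to 0 °C; short plug of neutral silica, used at once
Reagents that add atoms: none
Why: Reductive opening of an α,β-epoxy ketone by divalent samarium: two single-electron transfers to the C4 carbonyl group expel only the α-oxygen from C3, so the C2–O bond is never broken and C2 keeps its R configuration (C3 becomes CH2), while methanol at −90 °C should protonate alkoxide and enolate before ring opening or β-elimination sets in.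

Step 11
Reactants: 21 benzyl 2,4-bis(benzyloxy)-6-{[(2R)-7-(benzyloxy)-5-heptyl-2-hydroxy-4-oxochroman-2-yl]methyl}benzoate
Product: 22 2-{[(2R)-5-heptyl-2,7-dihydroxy-4-oxo-3,4-dihydro-2H-chromen-2-yl]methyl}-4,6-dihydroxybenzoic acid (target)
Conditions: H2 (1 atm), 10% Pd/C, EtOAc, 0 °C to rt; filtration through Celite, evaporation below 25 °C
Reagents that add atoms: none
Why: Catalytic hydrogenolysis cleaves only the four O–CH2Ph bonds (three ethers, one ester) under neutral conditions that touch none of the four bonds at C2, so the hemiketal should be released with its configuration intact, and the aryl ketone, flanked by two ortho substituents, is left alone.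

**Compound list**
1 | 4-(benzyloxy)phenol | Oc1ccc(OCc2ccccc2)cc1 | starting material
2 | 4-(benzyloxy)-2,6-dibromophenol | Oc1c(Br)cc(OCc2ccccc2)cc1Br | intermediate
3 | [4-(benzyloxy)-2,6-dibromophenoxy]trimethylsilane | C[Si](C)(C)Oc1c(Br)cc(OCc2ccccc2)cc1Br | intermediate
4 | lithium 4-(benzyloxy)-2-bromo-6-(trimethylsilyl)phenolate | [Li+].[O-]c1c(Br)cc(OCc2ccccc2)cc1[Si](C)(C)C | intermediate
5 | 4-(benzyloxy)-2-bromo-6-(trimethylsilyl)phenyl trifluoromethanesulfonate | C[Si](C)(C)c1cc(OCc2ccccc2)cc(Br)c1OS(=O)(=O)C(F)(F)F | intermediate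
6 | orsellinic acid | Cc1cc(O)cc(O)c1C(=O)O | starting material
7 | benzyl 2,4-bis(benzyloxy)-6-methylbenzoate | Cc1cc(OCc2ccccc2)cc(OCc2ccccc2)c1C(=O)OCc1ccccc1 | intermediate
8 | benzyl 2,4-bis(benzyloxy)-6-(lithiomethyl)benzoate | [Li]Cc1cc(OCc2ccccc2)cc(OCc2ccccc2)c1C(=O)OCc1ccccc1 | intermediate
9 | {3,5-bis(benzyloxy)-2-[(benzyloxy)carbonyl]phenyl}acetic acid | OC(=O)Cc1cc(OCc2ccccc2)cc(OCc2ccccc2)c1C(=O)OCc1ccccc1 | intermediate
10 | tert-butyl (triphenylphosphoranylidene)acetate | CC(C)(C)OC(=O)C=P(c1ccccc1)(c1ccccc1)c1ccccc1 | starting material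
11 | benzyl 2,4-bis(benzyloxy)-6-(2-chloro-2-oxoethyl)benzoate | ClC(=O)Cc1cc(OCc2ccccc2)cc(OCc2ccccc2)c1C(=O)OCc1ccccc1 | intermediate
12 | benzyl 2,4-bis(benzyloxy)-6-(2-oxoethenyl)benzoate (arylketene) | O=C=Cc1cc(OCc2ccccc2)cc(OCc2ccccc2)c1C(=O)OCc1ccccc1 | intermediate
13 | tert-butyl 4-{3,5-bis(benzyloxy)-2-[(benzyloxy)carbonyl]phenyl}buta-2,3-dienoate (racemic) | CC(C)(C)OC(=O)C=C=Cc1cc(OCc2ccccc2)cc(OCc2ccccc2)c1C(=O)OCc1ccccc1 | intermediate
14 | 4-{3,5-bis(benzyloxy)-2-[(benzyloxy)carbonyl]phenyl}buta-2,3-dienoic acid (racemic) | OC(=O)C=C=Cc1cc(OCc2ccccc2)cc(OCc2ccccc2)c1C(=O)OCc1ccccc1 | intermediate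
15 | 5-(benzyloxy)-3-bromobenzyne | BrC1=CC(OCc2ccccc2)=CC#C1 | intermediate
16 | benzyl 2,4-bis(benzyloxy)-6-{4-[4-(benzyloxy)-2-bromo-6-hydroxyphenyl]-4-oxobuta-1,2-dien-1-yl}benzoate (present as its phenolate) | Oc1cc(OCc2ccccc2)cc(Br)c1C(=O)C=C=Cc1cc(OCc2ccccc2)cc(OCc2ccccc2)c1C(=O)OCc1ccccc1 | intermediate
17 | benzyl 2,4-bis(benzyloxy)-6-{[7-(benzyloxy)-5-bromo-4-oxo-4H-chromen-2-yl]methyl}benzoate | O=C1C=C(Cc2cc(OCc3ccccc3)cc(OCc3ccccc3)c2C(=O)OCc2ccccc2)Oc2cc(OCc3ccccc3)cc(Br)c12 | intermediate
18 | heptylzinc bromide | CCCCCCC[Zn]Br | starting material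
19 | benzyl 2,4-bis(benzyloxy)-6-{[7-(benzyloxy)-5-heptyl-4-oxo-4H-chromen-2-yl]methyl}benzoate | CCCCCCCc1cc(OCc2ccccc2)cc2OC(Cc3cc(OCc4ccccc4)cc(OCc4ccccc4)c3C(=O)OCc3ccccc3)=CC(=O)c12 | intermediate
20 | benzyl 2,4-bis(benzyloxy)-6-{[(2R,3S)-7-(benzyloxy)-2,3-epoxy-5-heptyl-4-oxochroman-2-yl]methyl}benzoate | CCCCCCCc1cc(OCc2ccccc2)cc3c1C(=O)[C@H]4[C@@](O4)(Cc5cc(OCc6ccccc6)cc(OCc7ccccc7)c5C(=O)OCc8ccccc8)O3 | intermediate
21 | benzyl 2,4-bis(benzyloxy)-6-{[(2R)-7-(benzyloxy)-5-heptyl-2-hydroxy-4-oxochroman-2-yl]methyl}benzoate | CCCCCCCc1cc(OCc2ccccc2)cc3c1C(=O)C[C@@](O)(Cc5cc(OCc6ccccc6)cc(OCc7ccccc7)c5C(=O)OCc8ccccc8)O3 | intermediate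
22 | 2-{[(2R)-5-heptyl-2,7-dihydroxy-4-oxo-3,4-dihydro-2H-chromen-2-yl]methyl}-4,6-dihydroxybenzoic acid | CCCCCCCc1cc(O)cc2c1C(=O)C[C@@](O)(Cc1cc(O)cc(O)c1C(=O)O)O2 | target

**Totals**
- Total step count: 11.
- Longest linear sequence: 9 (steps 3 to 11, from orsellinic acid).

**Steps most likely to fail**

**Step 7.**
What may go wrong:
- protonation of the aryl anion before acyl transfer, which gives plain O-arylation;
- loss of bromide from the ortho-bromoaryl anion;
- thermal isomerisation or decarboxylation of the allenoate;
- attack of the deprotonated C2–CH2 group of the product on the ring C ester.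

The fallback uses no aryne. Ring A is bought with its heptyl chain, and ring B is made by Claisen condensation and cyclodehydration. It sets out from 9 and comes back at 19, so step 8 is also bypassed. Commercial 5-heptylresorcinol F1 is C-acetylated (AcOH, BF3·OEt2, 90 °C, Friedel–Crafts type, para to one hydroxyl group and ortho to the other) to 1-(2-heptyl-4,6-dihydroxyphenyl)ethanone F2. Its non-chelated hydroxyl group is benzylated (BnBr, K2CO3, acetone) to 1-[4-(benzyloxy)-2-heptyl-6-hydroxyphenyl]ethanone F3. Acid 9 is methylated (MeI, K2CO3, DMF) to benzyl 2,4-bis(benzyloxy)-6-(2-methoxy-2-oxoethyl)benzoate F4. Claisen condensation of the dianion of F3 (LiHMDS, THF, −78 °C to 0 °C) with F4 should give benzyl 2,4-bis(benzyloxy)-6-{4-[4-(benzyloxy)-2-heptyl-6-hydroxyphenyl]-2,4-dioxobutyl}benzoate F5. Cyclodehydration (TsOH cat., toluene, 60 °C) closes it to 19.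

**Step 9.**
What may go wrong:
- poor facial selectivity;
- sluggish oxygen transfer to the push–pull double bond;
- isomerisation of the oxirane on contact with acid or base.

The sense of induction must be checked on the first batch, and both enantiomers of the complex are equally available.

The fallback replaces asymmetric catalysis by resolution. It sets out from 19 and comes back at 20. Dimethyldioxirane alone (acetone/CH2Cl2, 0 °C to rt) should give the racemic cis-2,3-epoxide F6. Preparative HPLC on an amylose tris(3,5-dimethylphenylcarbamate) phase with neutral hexane/2-propanol separates 20 from its (2S,3R)-enantiomer F7, which is set aside.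

**Step 10.**
What may go wrong:
- erosion of configuration by ring–chain opening at the alkoxide stage;
- β-elimination back to the chromone;
- over-reduction of the ketone.

The fallback corrects the configuration at the end by a crystallisation-induced diastereomer transformation that uses the lability of the hemiketal. It sets out from 21 of whatever enantiomeric purity and comes back at 22. Hydrogenolysis as in step 11 gives the acid. The acid is slurried with enantiopure 1-phenylethylamine in 2-propanol/heptane at 40 °C. The amine forms the salts and also catalyses ring–chain tautomerism, so the material should collect in the less soluble 1-phenylethylammonium salt of the (2R)-acid F8. The matching antipode of the amine must be found by trial. Cold partition of the filtered salt between EtOAc and pH 3 citrate buffer returns 22.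

**Further compounds**
F1 | step 7 | 5-heptylresorcinol | CCCCCCCc1cc(O)cc(O)c1
F2 | step 7 | 1-(2-heptyl-4,6-dihydroxyphenyl)ethanone | CCCCCCCc1cc(O)cc(O)c1C(C)=O
F3 | step 7 | 1-[4-(benzyloxy)-2-heptyl-6-hydroxyphenyl]ethanone | CCCCCCCc1cc(OCc2ccccc2)cc(O)c1C(C)=O
F4 | step 7 | benzyl 2,4-bis(benzyloxy)-6-(2-methoxy-2-oxoethyl)benzoate | COC(=O)Cc1cc(OCc2ccccc2)cc(OCc2ccccc2)c1C(=O)OCc1ccccc1
F5 | step 7 | benzyl 2,4-bis(benzyloxy)-6-{4-[4-(benzyloxy)-2-heptyl-6-hydroxyphenyl]-2,4-dioxobutyl}benzoate | CCCCCCCc1cc(OCc2ccccc2)cc(O)c1C(=O)CC(=O)Cc1cc(OCc2ccccc2)cc(OCc2ccccc2)c1C(=O)OCc1ccccc1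
F6 | step 9 | racemic cis-2,3-epoxide corresponding to 20 | CCCCCCCc1cc(OCc2ccccc2)cc3c1C(=O)C4C(O4)(Cc5cc(OCc6ccccc6)cc(OCc7ccccc7)c5C(=O)OCc8ccccc8)O3
F7 | step 9 | (2S,3R)-enantiomer of 20 | CCCCCCCc1cc(OCc2ccccc2)cc3c1C(=O)[C@@H]4[C@](O4)(Cc5cc(OCc6ccccc6)cc(OCc7ccccc7)c5C(=O)OCc8ccccc8)O3
F8 | step 10 | 1-phenylethylammonium salt of 22 (the structure does not show the hand of the amine) | CCCCCCCc1cc(O)cc2c1C(=O)C[C@@](O)(Cc1cc(O)cc(O)c1C(=O)[O-])O2.CC(c1ccccc1)[NH3+]
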